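## Structural features

The target is a cembrane-type 14-membered carbocycle (ring atoms C1–C14) with a trisubstituted oxirane fused across C12–C13, that is, a 15-oxabicyclo[12.1.0]pentadecadiene. The ring carries an E trisubstituted alkene at C2=C3 (methyl on C3), a Z trisubstituted alkene at C8=C9 (methyl on C9) and a third methyl on the oxirane carbon C13. There are four stereocentres, all R. C12 and C13 are contiguous inside the oxirane, C1 (secondary allylic acetate) is separated from C13 only by the C14 methylene, and C6, which bears the exocyclic 2-acetoxyprop-2-yl group, is isolated between two methylenes and cannot be relayed from the others. The fragile groups are the ionisable allylic acetate at C1, the acid-sensitive trisubstituted oxirane, the tertiary acetate (hindered to make, prone to elimination under acid) and the Z alkene, which rules out any step that equilibrates C8=C9. The real difficulty is closing a 14-membered ring late, under conditions that an oxirane, two allylic systems and hydroxyl groups tolerate, with one isolated centre (C6) and three clustered centres (C1, C12, C13) already in place. The key step uses the array C1(O)–C2=C3(CH3)–C4. This array is what a 1,4-opening of a 2-isopropenyl oxirane spanning C1–C2 leaves behind when C5 arrives at C4, so the ring bond C4–C5, the E alkene and the free C1 hydroxyl come out of one isomerisation of an acyclic bis-oxirane.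

## Logic of the disconnections

**27 to 26.** The two acyl C–O bonds are cut first because the acetates are the groups least able to survive hydride, organometallic and reductive steps. This reduces the target to a diol. The forward step must esterify a hindered tertiary hydroxyl without ionising the allylic ester or opening the oxirane.

**26 to 25.** Two C5–S bonds are added in the backward direction. The sulfonyl groups are traceless activators that make C5 a soft carbon acid. The forward reductive cleavage must spare the oxirane, both alkenes and the allylic alcohol; no leaving group stands β to C5.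

**25 to 24.** The ring bond C4–C5 is cut, with transposition of the C2=C3 alkene back into a C1–C2 oxirane bearing an isopropenyl group. The cut is made here because the nucleophile and the electrophile are both latent in 24 and are unmasked together by the catalyst, under neutral conditions. The gain is a fully acyclic precursor. The forward step must attack the allyl terminus C4 and not C2, give the E alkene, and must not involve the second oxirane. The side-chain oxygen is left as a free hydroxyl in 24 and 25, which makes the already branched nucleophile smaller and removes any acyl-transfer pathway.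

**24 to 21 (through 23 and 22).** The C3=C4 methylene bond and then the two C–O bonds of the C1–C2 oxirane are cut. A secondary E-allylic alcohol is chosen as the epoxidation substrate so that one oxidation gives the methyl ketone directly. The forward epoxidation must be reagent-controlled and matched with the carbinol configuration; the methylenation must tolerate an epoxy ketone.

**21 to 15 and 17 (through 20, 19 and 18; 17 from 16).** The E alkene is traced back to an alkyne and the C14–C1 bond is cut between a primary epoxy triflate and an acetylide. This splits off the four-carbon unit C1–C3 plus the C3 methyl as a commercial chiral alkynol. The forward displacement must take place at a carbon next to a fully substituted oxirane carbon, in a molecule that carries acidic protons.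

**15 to 13 (through 14).** The C12–O and C13–O bonds are cut back to an E-allylic alcohol, so both oxirane centres come from one reagent-controlled epoxidation directed by the C14 hydroxyl. The forward step must leave C8=C9 alone, which it does because that alkene has no allylic hydroxyl.

**13 to 10 (through 12 and 11).** The two C5–S bonds are disconnected one at a time, down to a primary alcohol. No acid is then needed near the alkenes, and the second sulfonyl group is added only once the first has made C5 acidic. The forward steps must oxidise sulfur in the presence of two trisubstituted alkenes and sulfonylate carbon, not oxygen.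

**10 to 7 (through 9 and 8).** C5 is traced to the carbinol carbon of a vicinal diol (glycol cleavage in the forward direction), and the four C–CH3 bonds of two dimethyl carbinols are cut back to two esters. This turns the side chain and C5 into the two ends of a malate. The forward steps must not epimerise the carbon that becomes C6.

**7 to 5 and 6.** The C6–C7 bond is cut between an allylic bromide and the dianion of a hydroxy diester from the chiral pool. This sets the isolated C6 centre by 1,2-induction from a centre that is later destroyed. The demand is high anti selectivity and removal of the minor diastereomer, which would otherwise become the C6 enantiomer.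

**5 to 1 (through 4, 3 and 2).** The C7–Br bond, the silyl ether and the C14–O bond are removed to reach 1. C14 is oxygenated first because only while C7 still carries its acetate is the C8=C9 alkene deactivated towards allylic oxidation. The cost is one protecting-group exchange.

## Other disconnections considered

**Alternative 1:** The cuts are C9–C10 and C7–C8, and the Z alkene is assembled from three pieces. An organocopper reagent made from the magnesium reagent A2 would add syn across propyne A4 (C10 to C9, copper on C8), and the resulting alkenylcopper would be alkylated by the primary triflate A3 to give the acyclic alkene A1.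
- In its favour: it is convergent, it fixes the Z geometry by mechanism and not by purchase, and it needs no sulfur activation and no low-yielding allylic oxidation. On these points it is the better plan.
- Against it here: the step closes no ring, so a macrocyclisation between C3 and C4 would still have to be found. One option is hydroboration of the vinyl group and an intramolecular alkyl–alkenyl coupling with an alkenyl halide made from the methyl alkyne, which would also have to fix the E C2=C3 geometry.
- The alkenylcopper must alkylate a β-branched triflate next to a quaternary carbon, which is a sluggish combination.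
- The syn-diol acetonide must later be turned into the trans-oxirane with net retention (a double inversion), which costs extra steps.
- Comparison: both plans fix all stereocentres before ring closure (equal). The chosen plan is linear but its key step delivers the ring, the alkene and the carbinol at once; alternative 1 postpones the hardest problem.

**Alternative 2:** The cut is C6–C7. Deprotonation of the acyclic allylic sulfide A6 at C7 would give a sulfur-stabilised allyl anion that opens the gem-dimethyl oxirane at C6 with inversion and closes the ring to A5.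
- In its favour: ring closure, the C6 centre and the tertiary carbinol would all come from one step. In stereocentres built by the key step and in step count to the C6 unit it is the better plan. The driving force, release of oxirane strain, is equal.
- Against it here: the anion is ambident (attack through C9 would give a 12-membered ring), and the Z geometry of C8=C9 can leak in the allyl anion.
- The attacked carbon C6 is secondary but next to a fully substituted carbon.
- The strong base forces the C12–C13 oxirane to be carried as a diol acetonide and rebuilt later.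
- Reductive removal of an allylic sulfide can transpose or isomerise the alkene.
- Comparison: the chosen plan runs under neutral conditions, tolerates the second oxirane and free hydroxyls, and never makes C8=C9 part of a delocalised anion. It pays with two sulfonyl groups to install and remove.

**Alternative 3:** The cut is C13–C14. A Lewis-acid-mediated intramolecular aldol addition of the silyl dienol ether terminus C14 of A8 to its C13 α-chloro methyl ketone would give the macrocyclic enone A7, whose chlorohydrin would then be closed to the oxirane.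
- In its favour: the quaternary C13 and the ring would be formed together; both Sharpless epoxidations and all sulfur chemistry are avoided, which makes it the better plan in step count on paper. The tertiary acetate could be carried as such, which is equal or better.
- Against it here: a ketone is a poor electrophile for a macro-aldol, and facial control by the C12 chloride in a flexible macrocyclic transition state is uncertain.
- The α-chloro ketone centre is epimerisable.
- The β-hydroxy ketone can fragment by retro-aldol under the basic conditions needed for oxirane closure.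
- C1 would still need a reagent-controlled reduction.
- Comparison: the chosen plan sets C12, C13, C1 and C2 by reagent control on acyclic substrates, where the outcome is predictable, and closes the ring by an irreversible step.

Key step: step 19

Remark on the chemistry: the side-chain oxygen is carried as the free tertiary hydroxyl through the ring closure (24 and 25), and both acetates are put on in the last step.
Remark on the chemistry: the oxirane in 24 must be (1R,2R)-trans to deliver 1R, and C6, C12 and C13 must be R; both Sharpless epoxidations therefore use the D-(−)-tartrate series. For alternative 3 the silyl group of A8 is taken as trimethylsilyl.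

Step 1
Reactants: 1 neryl acetate, (2Z)-3,7-dimethylocta-2,6-dien-1-yl acetate
Product: 2 (2Z,6E)-8-hydroxy-3,7-dimethylocta-2,6-dien-1-yl acetate
Conditions: SeO2 (0.1 equiv), t-BuOOH (3 equiv), salicylic acid (0.1 equiv), CH2Cl2, rt
Reagents that add atoms: tert-butyl hydroperoxide, CC(C)(C)OO (oxygen relayed through SeO2, O=[Se]=O)
Why: Allylic oxidation with catalytic SeO2 (ene reaction, then [2,3]-sigmatropic shift) attacks the E methyl of the terminal trisubstituted alkene. The allylic acetate deactivates C8=C9 and its methyl, which is why this oxidation is placed before the C6–C7 bond is made.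

Step 2
Reactants: 2 (2Z,6E)-8-hydroxy-3,7-dimethylocta-2,6-dien-1-yl acetate
Product: 3 (2Z,6E)-8-[(tert-butyldiphenylsilyl)oxy]-3,7-dimethylocta-2,6-dien-1-yl acetate
Conditions: TBDPSCl, imidazole, CH2Cl2, 0 °C to rt
Reagents that add atoms: tert-butyldiphenylsilyl chloride, CC(C)(C)[Si](Cl)(c1ccccc1)c1ccccc1
Why: Silyl ether formation; the bulky silyl group should survive methanolysis, bromination, enolate, organometallic and oxidative steps and is removed later by fluoride.

Step 3
Reactants: 3 (2Z,6E)-8-[(tert-butyldiphenylsilyl)oxy]-3,7-dimethylocta-2,6-dien-1-yl acetate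
Product: 4 (2Z,6E)-8-[(tert-butyldiphenylsilyl)oxy]-3,7-dimethylocta-2,6-dien-1-ol
Conditions: K2CO3 (cat.), MeOH, rt
Reagents that add atoms: none
Why: Base-catalysed transesterification removes the primary acetate; the silyl ether is inert to carbonate in methanol.

Step 4
Reactants: 4 (2Z,6E)-8-[(tert-butyldiphenylsilyl)oxy]-3,7-dimethylocta-2,6-dien-1-ol
Product: 5 {[(2E,6Z)-8-bromo-2,6-dimethylocta-2,6-dien-1-yl]oxy}(tert-butyl)diphenylsilane
Conditions: CBr4, PPh3, CH2Cl2, 0 °C
Reagents that add atoms: carbon tetrabromide, BrC(Br)(Br)Br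
Why: Appel reaction; SN2 displacement of the oxyphosphonium salt under neutral conditions should keep the Z geometry and avoid allylic transposition.

Step 5
Reactants: 5 {[(2E,6Z)-8-bromo-2,6-dimethylocta-2,6-dien-1-yl]oxy}(tert-butyl)diphenylsilane; 6 dimethyl (2R)-2-hydroxybutanedioate (dimethyl (R)-malate)
Product: 7 dimethyl (2R,3S)-2-hydroxy-3-{(2Z,6E)-8-[(tert-butyldiphenylsilyl)oxy]-3,7-dimethylocta-2,6-dien-1-yl}butanedioate
Conditions: 6, LiN(iPr)2 (2.2 equiv), THF, −78 to −20 °C; then 5, −78 to −10 °C
Reagents that add atoms: none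
Why: Fráter–Seebach alkylation: the dilithium alkoxide–enolate of 6 is a rigid chelate that 5 should approach from the face opposite the methoxycarbonyl group on the carbinol carbon, giving the anti (2R,3S) product by SN2 at the primary allylic bromide. The new centre is the future C6. The minor syn diastereomer, which would become the C6 enantiomer, should be removed by chromatography here.

Step 6
Reactants: 7 dimethyl (2R,3S)-2-hydroxy-3-{(2Z,6E)-8-[(tert-butyldiphenylsilyl)oxy]-3,7-dimethylocta-2,6-dien-1-yl}butanedioate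
Product: 8 (3R,4S,6Z,10E)-12-[(tert-butyldiphenylsilyl)oxy]-4-(2-hydroxypropan-2-yl)-2,7,11-trimethyldodeca-6,10-diene-2,3-diol
Conditions: MeMgBr (7 equiv), CeCl3, THF, −78 to 0 °C
Reagents that add atoms: methylmagnesium bromide, C[Mg]Br
Why: Double addition of the methyl organometallic to each ester gives two dimethyl carbinols. The weakly basic cerium reagent should prevent enolisation of the intermediate methyl ketone and so keep the future C6 intact.

Step 7
Reactants: 8 (3R,4S,6Z,10E)-12-[(tert-butyldiphenylsilyl)oxy]-4-(2-hydroxypropan-2-yl)-2,7,11-trimethyldodeca-6,10-diene-2,3-diol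
Product: 10 (2S)-2-{(2Z,6E)-8-[(tert-butyldiphenylsilyl)oxy]-3,7-dimethylocta-2,6-dien-1-yl}-3-methylbutane-1,3-diol, via hydroxy aldehyde 9 (not isolated)
Conditions: NaIO4, THF–H2O (pH 7), 0 °C; then NaBH4, EtOH, 0 °C
Reagents that add atoms: none
Why: Periodate glycol cleavage (Malaprade reaction) cuts the only vicinal diol, releases acetone and unveils C5 as an aldehyde. Immediate borohydride reduction should prevent epimerisation or retro-aldol loss of the β-hydroxy aldehyde.

Step 8
Reactants: 10 (2S)-2-{(2Z,6E)-8-[(tert-butyldiphenylsilyl)oxy]-3,7-dimethylocta-2,6-dien-1-yl}-3-methylbutane-1,3-diol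
Product: 11 (3R,5Z,9E)-11-[(tert-butyldiphenylsilyl)oxy]-2,6,10-trimethyl-3-[(phenylsulfanyl)methyl]undeca-5,9-dien-2-ol
Conditions: PhSSPh, PBu3, pyridine, rt to 50 °C
Reagents that add atoms: diphenyl disulfide, c1ccc(cc1)SSc1ccccc1
Why: Mukaiyama–Hata thioetherification: the primary hydroxyl is activated as an alkoxyphosphonium salt and displaced by thiolate, while the tertiary hydroxyl cannot be activated. The configuration at C6 is untouched (the descriptor changes only by priority).

Step 9
Reactants: 11 (3R,5Z,9E)-11-[(tert-butyldiphenylsilyl)oxy]-2,6,10-trimethyl-3-[(phenylsulfanyl)methyl]undeca-5,9-dien-2-ol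
Product: 12 (3R,5Z,9E)-11-[(tert-butyldiphenylsilyl)oxy]-2,6,10-trimethyl-3-[(phenylsulfonyl)methyl]undeca-5,9-dien-2-ol
Conditions: (NH4)6Mo7O24·4H2O (10 mol %), H2O2 (30%), EtOH, 0 °C to rt
Reagents that add atoms: hydrogen peroxide, OO
Why: Molybdate-catalysed peroxide oxidation takes the sulfide through the sulfoxide to the sulfone; nucleophilic sulfur should be oxidised much faster than unactivated trisubstituted alkenes.

Step 10
Reactants: 12 (3R,5Z,9E)-11-[(tert-butyldiphenylsilyl)oxy]-2,6,10-trimethyl-3-[(phenylsulfonyl)methyl]undeca-5,9-dien-2-ol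
Product: 13 (3R,5Z,9E)-3-[bis(phenylsulfonyl)methyl]-11-[(tert-butyldiphenylsilyl)oxy]-2,6,10-trimethylundeca-5,9-dien-2-ol
Conditions: n-BuLi (3.1 equiv), THF, −78 to 0 °C; PhSO2F (1.1 equiv), −78 °C
Reagents that add atoms: benzenesulfonyl fluoride, O=S(=O)(F)c1ccccc1
Why: C-Sulfonylation of a metalated sulfone: n-BuLi forms the alkoxide and the doubly lithiated sulfone, which attacks the sulfonyl fluoride at sulfur to give the lithiated geminal bis-sulfone. Fluoride as leaving group avoids the α-halogenation seen with sulfonyl chlorides.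

Step 11
Reactants: 13 (3R,5Z,9E)-3-[bis(phenylsulfonyl)methyl]-11-[(tert-butyldiphenylsilyl)oxy]-2,6,10-trimethylundeca-5,9-dien-2-ol
Product: 14 (2E,6Z,9R)-9-[bis(phenylsulfonyl)methyl]-2,6,10-trimethylundeca-2,6-diene-1,10-diol
Conditions: Bu4NF, THF, 0 °C to rt
Reagents that add atoms: none
Why: Fluoride-induced desilylation frees the primary allylic alcohol needed as directing group; the bis-sulfone is only deprotonated reversibly.

Step 12
Reactants: 14 (2E,6Z,9R)-9-[bis(phenylsulfonyl)methyl]-2,6,10-trimethylundeca-2,6-diene-1,10-diol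
Product: 15 (3R,5Z)-3-[bis(phenylsulfonyl)methyl]-8-[(2R,3R)-3-(hydroxymethyl)-3-methyloxiran-2-yl]-2,6-dimethyloct-5-en-2-ol
Conditions: Ti(OiPr)4 (0.2 equiv), D-(−)-diethyl tartrate (0.25 equiv), t-BuOOH, 4 Å MS, CH2Cl2, −20 °C
Reagents that add atoms: tert-butyl hydroperoxide, CC(C)(C)OO
Why: Sharpless asymmetric epoxidation: with the D-(−)-tartrate the (E)-2-methylallylic alcohol should be oxidised on the face that gives the (2R,3R)-oxirane, which sets C12 and C13 as R,R by reagent control. C8=C9 has no allylic hydroxyl and should not react.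

Step 13
Reactants: 16 (2R)-but-3-yn-2-ol
Product: 17 tert-butyl{[(2R)-but-3-yn-2-yl]oxy}dimethylsilane
Conditions: TBSCl, imidazole, CH2Cl2, 0 °C to rt
Reagents that add atoms: tert-butyldimethylsilyl chloride, CC(C)(C)[Si](C)(C)Cl
Why: Silylation masks the secondary hydroxyl so that only the acetylide carbon of this piece can attack the triflate in the next step.

Step 14
Reactants: 15 (3R,5Z)-3-[bis(phenylsulfonyl)methyl]-8-[(2R,3R)-3-(hydroxymethyl)-3-methyloxiran-2-yl]-2,6-dimethyloct-5-en-2-ol; 17 tert-butyl{[(2R)-but-3-yn-2-yl]oxy}dimethylsilane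
Product: 20 (2R)-5-[(2R,3R)-3-{(3Z,6R)-6-[bis(phenylsulfonyl)methyl]-7-hydroxy-3,7-dimethyloct-3-en-1-yl}-2-methyloxiran-2-yl]pent-3-yn-2-ol, via epoxy triflate 18 (not isolated), via silyl-protected alkyne 19 (not isolated)
Conditions: Tf2O, 2,6-lutidine, CH2Cl2, −78 °C; crude 18 added to the lithium acetylide of 17 (n-BuLi, 5 equiv), THF–DMPU, −78 to −20 °C; then Bu4NF, 0 °C to rt
Reagents that add atoms: none
Why: Triflation of the primary epoxy alcohol and SN2 displacement by the lithium acetylide form C14–C1. Excess acetylide absorbs the hydroxyl and bis-sulfone protons, and the trisubstituted oxirane should not be opened without a Lewis acid. Fluoride then removes the secondary silyl ether in the same flask.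

Step 15
Reactants: 20 (2R)-5-[(2R,3R)-3-{(3Z,6R)-6-[bis(phenylsulfonyl)methyl]-7-hydroxy-3,7-dimethyloct-3-en-1-yl}-2-methyloxiran-2-yl]pent-3-yn-2-ol
Product: 21 (2R,3E)-5-[(2R,3R)-3-{(3Z,6R)-6-[bis(phenylsulfonyl)methyl]-7-hydroxy-3,7-dimethyloct-3-en-1-yl}-2-methyloxiran-2-yl]pent-3-en-2-ol
Conditions: NaAlH2(OCH2CH2OMe)2 (5 equiv), THF, 0 °C
Reagents that add atoms: none
Why: trans-Hydroalumination of the propargylic alcohol through its alkoxyaluminate (hydride to C2, aluminium on C1), then protonolysis, should give the E alkene only. Extra hydride is consumed by the hydroxyl and bis-sulfone protons.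

Step 16
Reactants: 21 (2R,3E)-5-[(2R,3R)-3-{(3Z,6R)-6-[bis(phenylsulfonyl)methyl]-7-hydroxy-3,7-dimethyloct-3-en-1-yl}-2-methyloxiran-2-yl]pent-3-en-2-ol
Product: 22 (1R)-1-[(2R,3R)-3-{[(2R,3R)-3-{(3Z,6R)-6-[bis(phenylsulfonyl)methyl]-7-hydroxy-3,7-dimethyloct-3-en-1-yl}-2-methyloxiran-2-yl]methyl}oxiran-2-yl]ethan-1-ol
Conditions: Ti(OiPr)4 (0.3 equiv), D-(−)-diisopropyl tartrate (0.4 equiv), t-BuOOH, 4 Å MS, CH2Cl2, −20 °C
Reagents that add atoms: tert-butyl hydroperoxide, CC(C)(C)OO
Why: Sharpless epoxidation of a secondary (E)-allylic alcohol in the matched sense: with the D-(−)-tartrate the (R)-carbinol is the fast-reacting enantiomer and should give the erythro epoxy alcohol on the same alkene face as a primary alcohol would. This sets C1 and C2 as R,R by reagent control; the carbinol centre is removed in the next step.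

Step 17
Reactants: 22 (1R)-1-[(2R,3R)-3-{[(2R,3R)-3-{(3Z,6R)-6-[bis(phenylsulfonyl)methyl]-7-hydroxy-3,7-dimethyloct-3-en-1-yl}-2-methyloxiran-2-yl]methyl}oxiran-2-yl]ethan-1-ol
Product: 23 1-[(2S,3R)-3-{[(2R,3R)-3-{(3Z,6R)-6-[bis(phenylsulfonyl)methyl]-7-hydroxy-3,7-dimethyloct-3-en-1-yl}-2-methyloxiran-2-yl]methyl}oxiran-2-yl]ethan-1-one
Conditions: Dess–Martin periodinane, NaHCO3, CH2Cl2, 0 °C to rt
Reagents that add atoms: none
Why: Dess–Martin oxidation of the secondary epoxy alcohol under bicarbonate buffer gives the α,β-epoxy ketone without touching the oxiranes or the tertiary alcohol. The descriptor at C2 changes from R to S by priority only.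

Step 18
Reactants: 23 1-[(2S,3R)-3-{[(2R,3R)-3-{(3Z,6R)-6-[bis(phenylsulfonyl)methyl]-7-hydroxy-3,7-dimethyloct-3-en-1-yl}-2-methyloxiran-2-yl]methyl}oxiran-2-yl]ethan-1-one
Product: 24 (3R,5Z)-3-[bis(phenylsulfonyl)methyl]-2,6-dimethyl-8-[(2R,3R)-3-methyl-3-{[(2R,3R)-3-(prop-1-en-2-yl)oxiran-2-yl]methyl}oxiran-2-yl]oct-5-en-2-ol
Conditions: Ph3PCH3Br, KN(SiMe3)2 (4 equiv of ylide), THF, −78 to 0 °C
Reagents that add atoms: methyltriphenylphosphonium bromide, C[P+](c1ccccc1)(c1ccccc1)c1ccccc1.[Br-]
Why: Wittig methylenation of the methyl ketone with a salt-free ylide builds C3=C4 and completes the isopropenyl oxirane. Excess ylide absorbs the acidic protons, and the oxirane α-hydrogen is not acidic enough for C2 to epimerise.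

Step 19
Reactants: 24 (3R,5Z)-3-[bis(phenylsulfonyl)methyl]-2,6-dimethyl-8-[(2R,3R)-3-methyl-3-{[(2R,3R)-3-(prop-1-en-2-yl)oxiran-2-yl]methyl}oxiran-2-yl]oct-5-en-2-ol
Product: 25 (1R,3R,4E,8R,10Z,14R)-8-(2-hydroxypropan-2-yl)-1,5,11-trimethyl-7,7-bis(phenylsulfonyl)-15-oxabicyclo[12.1.0]pentadeca-4,10-dien-3-ol
Conditions: Pd(PPh3)4 (10 mol %), THF, 65 °C, syringe-pump addition of 24, final 0.005 M
Reagents that add atoms: none
Why: Zerovalent palladium ionises the allylic C2–O bond of the isopropenyl oxirane with inversion and gives a zwitterionic π-allylpalladium species over C2–C3–C4; its C1 alkoxide removes the acidic C5–H of the bis-sulfone, so the nucleophile appears only where an electrophile already exists and no external base is needed. The stabilised carbanion then attacks the allyl ligand anti to palladium at the unsubstituted terminus C4, forming C4–C5 and releasing the catalyst; this is a Tsuji–Trost alkylation run as an isomerisation, and the closest known reaction type is the palladium-catalysed macrocyclisation of vinyl oxiranes carrying a bis(sulfonyl)methyl pronucleophile under neutral conditions. The ring closes in the 14-membered mode by attack at the allyl terminus remote from the tether, so that all three allyl carbons become ring atoms, in preference to the 12-membered mode at C2, because C4 is a free methylene whereas C2 is secondary and flanked by the carbinol. No stereocentre is created: C1 keeps its configuration because its C–O bond is never broken, and the configuration at C2 is given up on purpose. The E geometry of C2=C3 should follow from the syn π-allyl isomer, reached by π–σ–π equilibration before the slow ring closure, although the C3 methyl makes this preference smaller than in an unsubstituted allyl system. Only the allylic oxirane can ionise, so the C12–C13 oxirane, the tertiary hydroxyl (a far weaker nucleophile than the soft carbanion) and the Z alkene are spectators, and release of ring strain makes the isomerisation irreversible. The branch at C6 next to the nucleophilic carbon has no close analogy in this reaction class; it is answered by leaving the tertiary carbinol free instead of acylated and by slow addition at high dilution, which should suppress oligomers.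

Step 20
Reactants: 25 (1R,3R,4E,8R,10Z,14R)-8-(2-hydroxypropan-2-yl)-1,5,11-trimethyl-7,7-bis(phenylsulfonyl)-15-oxabicyclo[12.1.0]pentadeca-4,10-dien-3-ol
Product: 26 (1R,3R,4E,8R,10Z,14R)-8-(2-hydroxypropan-2-yl)-1,5,11-trimethyl-15-oxabicyclo[12.1.0]pentadeca-4,10-dien-3-ol
Conditions: Na/Hg (5%), Na2HPO4, MeOH–THF, −20 to 0 °C
Reagents that add atoms: none
Why: Dissolving-metal reductive desulfonylation cleaves both C5–S bonds by electron transfer, each carbanion being protonated by methanol. The phosphate buffer keeps the medium near neutral so that the oxirane and the allylic alcohol should survive, and no leaving group stands β to C5.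

Step 21
Reactants: 26 (1R,3R,4E,8R,10Z,14R)-8-(2-hydroxypropan-2-yl)-1,5,11-trimethyl-15-oxabicyclo[12.1.0]pentadeca-4,10-dien-3-ol
Product: 27 (1R,3R,4E,8R,10Z,14R)-8-[2-(acetyloxy)propan-2-yl]-1,5,11-trimethyl-15-oxabicyclo[12.1.0]pentadeca-4,10-dien-3-yl acetate (CNP0282098.2)
Conditions: Ac2O, Et3N, DMAP, CH2Cl2, rt to 40 °C
Reagents that add atoms: acetic anhydride, CC(=O)OC(C)=O
Why: Steglich-type DMAP-catalysed acylation should esterify the secondary allylic hydroxyl quickly and the tertiary hydroxyl on longer reaction; no stereocentre is touched.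

## Compound list

1 | neryl acetate, (2Z)-3,7-dimethylocta-2,6-dien-1-yl acetate | CC(=O)OC/C=C(/C)CCC=C(C)C | starting material
2 | (2Z,6E)-8-hydroxy-3,7-dimethylocta-2,6-dien-1-yl acetate | CC(=O)OC/C=C(/C)CC/C=C(\C)CO | intermediate
3 | (2Z,6E)-8-[(tert-butyldiphenylsilyl)oxy]-3,7-dimethylocta-2,6-dien-1-yl acetate | CC(=O)OC/C=C(/C)CC/C=C(\C)CO[Si](c1ccccc1)(c1ccccc1)C(C)(C)C | intermediate
4 | (2Z,6E)-8-[(tert-butyldiphenylsilyl)oxy]-3,7-dimethylocta-2,6-dien-1-ol | OC/C=C(/C)CC/C=C(\C)CO[Si](c1ccccc1)(c1ccccc1)C(C)(C)C | intermediate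
5 | {[(2E,6Z)-8-bromo-2,6-dimethylocta-2,6-dien-1-yl]oxy}(tert-butyl)diphenylsilane | BrC/C=C(/C)CC/C=C(\C)CO[Si](c1ccccc1)(c1ccccc1)C(C)(C)C | intermediate
6 | dimethyl (2R)-2-hydroxybutanedioate (dimethyl (R)-malate) | COC(=O)C[C@@H](O)C(=O)OC | starting material
7 | dimethyl (2R,3S)-2-hydroxy-3-{(2Z,6E)-8-[(tert-butyldiphenylsilyl)oxy]-3,7-dimethylocta-2,6-dien-1-yl}butanedioate | COC(=O)[C@H](O)[C@@H](C(=O)OC)C/C=C(/C)CC/C=C(\C)CO[Si](c1ccccc1)(c1ccccc1)C(C)(C)C | intermediate
8 | (3R,4S,6Z,10E)-12-[(tert-butyldiphenylsilyl)oxy]-4-(2-hydroxypropan-2-yl)-2,7,11-trimethyldodeca-6,10-diene-2,3-diol | CC(C)(O)[C@H](O)[C@@H](C(C)(C)O)C/C=C(/C)CC/C=C(\C)CO[Si](c1ccccc1)(c1ccccc1)C(C)(C)C | intermediate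
9 | (2R,4Z,8E)-10-[(tert-butyldiphenylsilyl)oxy]-2-(2-hydroxypropan-2-yl)-5,9-dimethyldeca-4,8-dienal | O=C[C@@H](C(C)(C)O)C/C=C(/C)CC/C=C(\C)CO[Si](c1ccccc1)(c1ccccc1)C(C)(C)C | intermediate
10 | (2S)-2-{(2Z,6E)-8-[(tert-butyldiphenylsilyl)oxy]-3,7-dimethylocta-2,6-dien-1-yl}-3-methylbutane-1,3-diol | OC[C@@H](C(C)(C)O)C/C=C(/C)CC/C=C(\C)CO[Si](c1ccccc1)(c1ccccc1)C(C)(C)C | intermediate
11 | (3R,5Z,9E)-11-[(tert-butyldiphenylsilyl)oxy]-2,6,10-trimethyl-3-[(phenylsulfanyl)methyl]undeca-5,9-dien-2-ol | c1ccccc1SC[C@@H](C(C)(C)O)C/C=C(/C)CC/C=C(\C)CO[Si](c1ccccc1)(c1ccccc1)C(C)(C)C | intermediate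
12 | (3R,5Z,9E)-11-[(tert-butyldiphenylsilyl)oxy]-2,6,10-trimethyl-3-[(phenylsulfonyl)methyl]undeca-5,9-dien-2-ol | O=S(=O)(c1ccccc1)C[C@@H](C(C)(C)O)C/C=C(/C)CC/C=C(\C)CO[Si](c1ccccc1)(c1ccccc1)C(C)(C)C | intermediate
13 | (3R,5Z,9E)-3-[bis(phenylsulfonyl)methyl]-11-[(tert-butyldiphenylsilyl)oxy]-2,6,10-trimethylundeca-5,9-dien-2-ol | O=S(=O)(c1ccccc1)C(S(=O)(=O)c1ccccc1)[C@@H](C(C)(C)O)C/C=C(/C)CC/C=C(\C)CO[Si](c1ccccc1)(c1ccccc1)C(C)(C)C | intermediate
14 | (2E,6Z,9R)-9-[bis(phenylsulfonyl)methyl]-2,6,10-trimethylundeca-2,6-diene-1,10-diol | O=S(=O)(c1ccccc1)C(S(=O)(=O)c1ccccc1)[C@@H](C(C)(C)O)C/C=C(/C)CC/C=C(\C)CO | intermediate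
15 | (3R,5Z)-3-[bis(phenylsulfonyl)methyl]-8-[(2R,3R)-3-(hydroxymethyl)-3-methyloxiran-2-yl]-2,6-dimethyloct-5-en-2-ol | O=S(=O)(c1ccccc1)C(S(=O)(=O)c1ccccc1)[C@@H](C(C)(C)O)C/C=C(/C)CC[C@H]1O[C@]1(C)CO | intermediate
16 | (2R)-but-3-yn-2-ol | C[C@@H](O)C#C | starting material
17 | tert-butyl{[(2R)-but-3-yn-2-yl]oxy}dimethylsilane | C[C@@H](O[Si](C)(C)C(C)(C)C)C#C | intermediate
18 | [(2R,3R)-3-{(3Z,6R)-6-[bis(phenylsulfonyl)methyl]-7-hydroxy-3,7-dimethyloct-3-en-1-yl}-2-methyloxiran-2-yl]methyl trifluoromethanesulfonate | O=S(=O)(c1ccccc1)C(S(=O)(=O)c1ccccc1)[C@@H](C(C)(C)O)C/C=C(/C)CC[C@H]1O[C@]1(C)COS(=O)(=O)C(F)(F)F | intermediate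
19 | tert-butyl{[(2R)-5-[(2R,3R)-3-{(3Z,6R)-6-[bis(phenylsulfonyl)methyl]-7-hydroxy-3,7-dimethyloct-3-en-1-yl}-2-methyloxiran-2-yl]pent-3-yn-2-yl]oxy}dimethylsilane | O=S(=O)(c1ccccc1)C(S(=O)(=O)c1ccccc1)[C@@H](C(C)(C)O)C/C=C(/C)CC[C@H]1O[C@]1(C)CC#C[C@@H](C)O[Si](C)(C)C(C)(C)C | intermediate
20 | (2R)-5-[(2R,3R)-3-{(3Z,6R)-6-[bis(phenylsulfonyl)methyl]-7-hydroxy-3,7-dimethyloct-3-en-1-yl}-2-methyloxiran-2-yl]pent-3-yn-2-ol | O=S(=O)(c1ccccc1)C(S(=O)(=O)c1ccccc1)[C@@H](C(C)(C)O)C/C=C(/C)CC[C@H]1O[C@]1(C)CC#C[C@@H](C)O | intermediate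
21 | (2R,3E)-5-[(2R,3R)-3-{(3Z,6R)-6-[bis(phenylsulfonyl)methyl]-7-hydroxy-3,7-dimethyloct-3-en-1-yl}-2-methyloxiran-2-yl]pent-3-en-2-ol | O=S(=O)(c1ccccc1)C(S(=O)(=O)c1ccccc1)[C@@H](C(C)(C)O)C/C=C(/C)CC[C@H]1O[C@]1(C)C/C=C/[C@@H](C)O | intermediate
22 | (1R)-1-[(2R,3R)-3-{[(2R,3R)-3-{(3Z,6R)-6-[bis(phenylsulfonyl)methyl]-7-hydroxy-3,7-dimethyloct-3-en-1-yl}-2-methyloxiran-2-yl]methyl}oxiran-2-yl]ethan-1-ol | O=S(=O)(c1ccccc1)C(S(=O)(=O)c1ccccc1)[C@@H](C(C)(C)O)C/C=C(/C)CC[C@H]1O[C@]1(C)C[C@H]2O[C@@H]2[C@@H](C)O | intermediate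
23 | 1-[(2S,3R)-3-{[(2R,3R)-3-{(3Z,6R)-6-[bis(phenylsulfonyl)methyl]-7-hydroxy-3,7-dimethyloct-3-en-1-yl}-2-methyloxiran-2-yl]methyl}oxiran-2-yl]ethan-1-one | O=S(=O)(c1ccccc1)C(S(=O)(=O)c1ccccc1)[C@@H](C(C)(C)O)C/C=C(/C)CC[C@H]1O[C@]1(C)C[C@H]2O[C@@H]2C(C)=O | intermediate
24 | (3R,5Z)-3-[bis(phenylsulfonyl)methyl]-2,6-dimethyl-8-[(2R,3R)-3-methyl-3-{[(2R,3R)-3-(prop-1-en-2-yl)oxiran-2-yl]methyl}oxiran-2-yl]oct-5-en-2-ol | O=S(=O)(c1ccccc1)C(S(=O)(=O)c1ccccc1)[C@@H](C(C)(C)O)C/C=C(/C)CC[C@H]1O[C@]1(C)C[C@H]2O[C@@H]2C(C)=C | intermediate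
25 | (1R,3R,4E,8R,10Z,14R)-8-(2-hydroxypropan-2-yl)-1,5,11-trimethyl-7,7-bis(phenylsulfonyl)-15-oxabicyclo[12.1.0]pentadeca-4,10-dien-3-ol | O[C@H]1/C=C(\C)CC(S(=O)(=O)c2ccccc2)(S(=O)(=O)c3ccccc3)[C@@H](C(C)(C)O)C/C=C(/C)CC[C@H]4O[C@]4(C)C1 | intermediate
26 | (1R,3R,4E,8R,10Z,14R)-8-(2-hydroxypropan-2-yl)-1,5,11-trimethyl-15-oxabicyclo[12.1.0]pentadeca-4,10-dien-3-ol | O[C@H]1/C=C(\C)CC[C@@H](C(C)(C)O)C/C=C(/C)CC[C@H]2O[C@]2(C)C1 | intermediate
27 | (1R,3R,4E,8R,10Z,14R)-8-[2-(acetyloxy)propan-2-yl]-1,5,11-trimethyl-15-oxabicyclo[12.1.0]pentadeca-4,10-dien-3-yl acetate (CNP0282098.2) | CC(=O)O[C@H]1/C=C(\C)CC[C@@H](C(C)(C)OC(C)=O)C/C=C(/C)CC[C@H]2O[C@]2(C)C1 | target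

## Step count and least certain steps

Total step count: 21. Longest linear sequence: 20 steps (1 to 27 through steps 1–12 and 14–21); step 13 is a one-step side branch.

**Step 19 (key step).** The most likely failure is that C–C bond formation by the branched carbanion is too slow. The zwitterion would then be diverted by proton loss or hydride shift to a dienol or enone, by intermolecular alkylation to oligomers, or by leakage through the anti allyl isomer to the Z alkene. The fallback sets out from 24 and returns at 25; it separates ionisation from ring closure and closes the ring thermally without a catalyst.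
- Acetic acid is added 1,4 to the oxirane under the same zerovalent palladium catalysis, a fast capture by an unhindered external nucleophile, to give the (E)-4-acetoxy allylic alcohol F1.
- Methanolysis (K2CO3, MeOH) gives the allylic diol F2.
- Corey–Kim chlorination (NCS, Me2S, CH2Cl2, −20 °C), which selects the primary allylic hydroxyl, gives the allylic chloride F3.
- The preformed caesium bis-sulfonyl carbanion is alkylated intramolecularly (Cs2CO3, DMF, high dilution, 50–70 °C) in a malonate-type SN2 macro-alkylation that gives 25. The E alkene prevents competing O-alkylation by the C1 hydroxyl.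

**Step 14.** Proton transfer from the bis-sulfone and the hydroxyl to the acetylide may leave a carbanion or alkoxide that competes for the triflate. Displacement at a carbon next to the fully substituted oxirane carbon is also slower than usual, so the triflate may decompose first. The fallback sets out from 12 and returns at 19; it changes the order so that no carbon acid is present during the displacement.
- 12 is desilylated (Bu4NF) to the mono-sulfone allylic alcohol F4.
- F4 is epoxidised as in step 12 to the epoxy alcohol F5.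
- F5 is converted into the triflate F6 and coupled with the lithium acetylide of 17 to give the silyl-protected alkyne F7.
- F7 is C-sulfonylated as in step 10 to give 19, which is desilylated to 20.

**Step 15.** The aluminium hydride may over-reduce, opening the C12–C13 oxirane at C12 or attacking a sulfonyl group, because three acidic sites force a large excess of reagent. The fallback sets out from 20 and returns at 21. Ruthenium-catalysed trans-hydrosilylation ([Cp*Ru(MeCN)3]PF6, (EtO)3SiH, CH2Cl2, 0 °C) gives the (Z)-alkenylsilane F8, and protodesilylation (Bu4NF, CuI, THF) gives 21 without any hydride reagent.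

**Step 10.** The second metalation may be incomplete or may go to the ortho position of the phenyl ring, and the alkoxide may be sulfonylated. The fallback sets out from 12 and returns at 13. The monolithiated sulfone (n-BuLi, 2 equiv) is sulfenylated with PhSSPh to the α-phenylsulfanyl sulfone F9 (mixture of epimers at the new centre), and the sulfide is oxidised as in step 9 to 13.

**Step 21.** Acylation of the tertiary hydroxyl may be sluggish, and forcing conditions may ionise the allylic acetate or open the oxirane. The fallback sets out from 24 and returns at 27; it puts the tertiary acetate on before any allylic ester exists.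
- 24 is acetylated (Ac2O, Et3N, DMAP) to the tertiary acetate F10.
- F10 is cyclised as in step 19 to the macrocyclic hydroxy acetate F11.
- F11 is desulfonylated as in step 20 to F12.
- The secondary hydroxyl of F12 is acetylated under mild conditions (Ac2O, pyridine) to give 27.

## Further compounds

F1 | step 19 | (2E,4R)-5-[(2R,3R)-3-{(3Z,6R)-6-[bis(phenylsulfonyl)methyl]-7-hydroxy-3,7-dimethyloct-3-en-1-yl}-2-methyloxiran-2-yl]-4-hydroxy-2-methylpent-2-en-1-yl acetate | O=S(=O)(c1ccccc1)C(S(=O)(=O)c1ccccc1)[C@@H](C(C)(C)O)C/C=C(/C)CC[C@H]1O[C@]1(C)C[C@@H](O)/C=C(\C)COC(C)=O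
F2 | step 19 | (2E,4R)-5-[(2R,3R)-3-{(3Z,6R)-6-[bis(phenylsulfonyl)methyl]-7-hydroxy-3,7-dimethyloct-3-en-1-yl}-2-methyloxiran-2-yl]-2-methylpent-2-ene-1,4-diol | O=S(=O)(c1ccccc1)C(S(=O)(=O)c1ccccc1)[C@@H](C(C)(C)O)C/C=C(/C)CC[C@H]1O[C@]1(C)C[C@@H](O)/C=C(\C)CO
F3 | step 19 | (2R,3E)-1-[(2R,3R)-3-{(3Z,6R)-6-[bis(phenylsulfonyl)methyl]-7-hydroxy-3,7-dimethyloct-3-en-1-yl}-2-methyloxiran-2-yl]-5-chloro-4-methylpent-3-en-2-ol | O=S(=O)(c1ccccc1)C(S(=O)(=O)c1ccccc1)[C@@H](C(C)(C)O)C/C=C(/C)CC[C@H]1O[C@]1(C)C[C@@H](O)/C=C(\C)CCl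
F4 | step 14 | (2E,6Z,9R)-2,6,10-trimethyl-9-[(phenylsulfonyl)methyl]undeca-2,6-diene-1,10-diol | O=S(=O)(c1ccccc1)C[C@@H](C(C)(C)O)C/C=C(/C)CC/C=C(\C)CO
F5 | step 14 | (3R,5Z)-8-[(2R,3R)-3-(hydroxymethyl)-3-methyloxiran-2-yl]-2,6-dimethyl-3-[(phenylsulfonyl)methyl]oct-5-en-2-ol | O=S(=O)(c1ccccc1)C[C@@H](C(C)(C)O)C/C=C(/C)CC[C@H]1O[C@]1(C)CO
F6 | step 14 | [(2R,3R)-3-{(3Z,6R)-7-hydroxy-3,7-dimethyl-6-[(phenylsulfonyl)methyl]oct-3-en-1-yl}-2-methyloxiran-2-yl]methyl trifluoromethanesulfonate | O=S(=O)(c1ccccc1)C[C@@H](C(C)(C)O)C/C=C(/C)CC[C@H]1O[C@]1(C)COS(=O)(=O)C(F)(F)F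
F7 | step 14 | tert-butyl{[(2R)-5-[(2R,3R)-3-{(3Z,6R)-7-hydroxy-3,7-dimethyl-6-[(phenylsulfonyl)methyl]oct-3-en-1-yl}-2-methyloxiran-2-yl]pent-3-yn-2-yl]oxy}dimethylsilane | O=S(=O)(c1ccccc1)C[C@@H](C(C)(C)O)C/C=C(/C)CC[C@H]1O[C@]1(C)CC#C[C@@H](C)O[Si](C)(C)C(C)(C)C
F8 | step 15 | (2R,3Z)-5-[(2R,3R)-3-{(3Z,6R)-6-[bis(phenylsulfonyl)methyl]-7-hydroxy-3,7-dimethyloct-3-en-1-yl}-2-methyloxiran-2-yl]-4-(triethoxysilyl)pent-3-en-2-ol | O=S(=O)(c1ccccc1)C(S(=O)(=O)c1ccccc1)[C@@H](C(C)(C)O)C/C=C(/C)CC[C@H]1O[C@]1(C)C/C([Si](OCC)(OCC)OCC)=C/[C@@H](C)O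
F9 | step 10 | (3R,5Z,9E)-11-[(tert-butyldiphenylsilyl)oxy]-2,6,10-trimethyl-3-[(phenylsulfanyl)(phenylsulfonyl)methyl]undeca-5,9-dien-2-ol (epimers at the sulfur-bearing carbon) | O=S(=O)(c1ccccc1)C(Sc1ccccc1)[C@@H](C(C)(C)O)C/C=C(/C)CC/C=C(\C)CO[Si](c1ccccc1)(c1ccccc1)C(C)(C)C
F10 | step 21 | (3R,5Z)-3-[bis(phenylsulfonyl)methyl]-2,6-dimethyl-8-[(2R,3R)-3-methyl-3-{[(2R,3R)-3-(prop-1-en-2-yl)oxiran-2-yl]methyl}oxiran-2-yl]oct-5-en-2-yl acetate | O=S(=O)(c1ccccc1)C(S(=O)(=O)c1ccccc1)[C@@H](C(C)(C)OC(C)=O)C/C=C(/C)CC[C@H]1O[C@]1(C)C[C@H]2O[C@@H]2C(C)=C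
F11 | step 21 | 2-[(1R,3R,4E,8R,10Z,14R)-3-hydroxy-1,5,11-trimethyl-7,7-bis(phenylsulfonyl)-15-oxabicyclo[12.1.0]pentadeca-4,10-dien-8-yl]propan-2-yl acetate | O[C@H]1/C=C(\C)CC(S(=O)(=O)c2ccccc2)(S(=O)(=O)c3ccccc3)[C@@H](C(C)(C)OC(C)=O)C/C=C(/C)CC[C@H]4O[C@]4(C)C1
F12 | step 21 | 2-[(1R,3R,4E,8R,10Z,14R)-3-hydroxy-1,5,11-trimethyl-15-oxabicyclo[12.1.0]pentadeca-4,10-dien-8-yl]propan-2-yl acetate | O[C@H]1/C=C(\C)CC[C@@H](C(C)(C)OC(C)=O)C/C=C(/C)CC[C@H]2O[C@]2(C)C1
A1 | alternative 1 | acyclic Z-trisubstituted alkene holding C4–C14, C1 and the but-2-ynyl end (terminal vinyl at C4=C5, triethylsilyl ether on the C6 side chain, C12/C13 acetonide, C1 tert-butyldimethylsilyl ether) | C=C[C@@H](C(C)(C)O[Si](CC)(CC)CC)C/C=C(/C)CC[C@H]1OC(C)(C)O[C@]1(C)C[C@@H](O[Si](C)(C)C(C)(C)C)C#CC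
A2 | alternative 1 | bromomagnesium reagent at C10 carrying C11–C14, the C12/C13 acetonide, the C1 silyl ether and the methyl alkyne | Br[Mg]CC[C@H]1OC(C)(C)O[C@]1(C)C[C@@H](O[Si](C)(C)C(C)(C)C)C#CC
A3 | alternative 1 | primary C7 triflate carrying C6 with its triethylsilyloxy-isopropyl group and the C4=C5 vinyl group | C=C[C@@H](C(C)(C)O[Si](CC)(CC)CC)COS(=O)(=O)C(F)(F)F
A4 | alternative 1 | propyne | CC#C
A5 | alternative 2 | 14-membered ring with tertiary alcohol on the C6 side chain, phenylsulfanyl group at C7, C12/C13 acetonide and C1 silyl ether | CC(C)(C)[Si](C)(C)O[C@H]1/C=C(\C)CC[C@@H](C(C)(C)O)C(Sc2ccccc2)/C=C(/C)CC[C@H]3OC(C)(C)O[C@]3(C)C1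
A6 | alternative 2 | acyclic (Z)-allylic phenyl sulfide at C7 with the gem-dimethyl oxirane at C6, C12/C13 acetonide and C1 silyl ether | c1ccccc1SC/C=C(/C)CC[C@H]2OC(C)(C)O[C@]2(C)C[C@@H](O[Si](C)(C)C(C)(C)C)/C=C(\C)CC[C@H]3OC3(C)C
A7 | alternative 3 | 14-membered enone with C13 tertiary alcohol and C12 chloride | O=C1/C=C(\C)CC[C@@H](C(C)(C)OC(C)=O)C/C=C(/C)CC[C@H](Cl)[C@@](O)(C)C1
A8 | alternative 3 | acyclic α-chloro methyl ketone (C12 chloride, C13 ketone) with a 2-(trimethylsilyloxy)diene terminus at C14=C1 | C=C(O[Si](C)(C)C)/C=C(\C)CC[C@@H](C(C)(C)OC(C)=O)C/C=C(/C)CC[C@H](Cl)C(C)=O
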